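| flask | free monomer | transfer agent | initiator | impurity | remark | time |
|---|---|---|---|---|---|---|
| Thursday's | 0.25 M | 7.5 mM | 11 mM | 3.1 mM | run made earlier |  |
| Sunday's | 0.25 M | 7.5 mM | 120 mM | 3.1 mM | run made earlier |  |
| Wednesday's | 0.22 M | 7.5 mM | 21 mM | 3.1 mM | run made earlier |  |
| epsilon | 0.50 M | 7.50 mM | 8.0 mM | 3.1 mM |  | 2.5 h |
| eta | 0.060 M | 7.50 mM | 80 mM | 0.80 mM |  | 2.5 h |
| theta | 0.080 M | 7.50 mM | 15 mM | 3.1 mM |  | 2.5 h |
| gamma | 0.25 M | 7.50 mM | 21 mM | 3.1 mM |  | 2.5 h |

| run | time / min | monomer in chains / % | free monomer / % |
|---|---|---|---|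
| Thursday's | 8.00 | 2.9 | 88.6 |
| Thursday's | 20.0 | 4.0 | 75.8 |
| Thursday's | 50.0 | 5.4 | 51.8 |
| Thursday's | 120 | 7.8 | 20.8 |
| Sunday's | 25.0 | 53.6 | 26.0 |
| Sunday's | 50.0 | 61.3 | 9.9 |
| Sunday's | 80.0 | 63.9 | 2.4 |
| Sunday's | 120 | 64.6 | 0.6 |
| Wednesday's | 25.0 | 11.1 | 65.1 |
| Wednesday's | 50.0 | 13.2 | 44.4 |
| Wednesday's | 80.0 | 15.8 | 28.2 |
| Wednesday's | 120 | 17.3 | 15.5 |

(standard deviation of a reading: 0.3 percentage points)

- no earlier run changes the charge of impurity; that part of a forecast is a guess

1. ranking by amount of monomer in chains, in percent of the free monomer charged, from high to low, at 2.5 h (epsilon / eta / theta / gamma)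
2. the amount of monomer in chains, in percent of the free monomer charged of the flask you put first, at 2.5 h
3. the amount of monomer in chains, in percent of the free monomer charged of the flask you put last, at 2.5 h

- At early times Thursday's run had 2.9 % of its monomer in chains by 8.00 min, close to the 3.16 % of the monomer charge that initiator beyond impurity (active initiator) amounted to, so I asked what competes with capture, the taking up of free monomer by initiator.
- From 50.0 min to 120 min in Thursday's run, free monomer fell at 0.0130 min⁻¹, and chains took 7.74 % of that fall. So the loss constant, the first-order rate constant with which free monomer leaves other than into chains, read 0.0120 min⁻¹.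
- I treated eta as a race: the yield in chains is the pseudo-first-order capture rate over capture plus loss. Subtracting eta's impurity from its initiator is a guess, since no earlier run changes that charge.
- For the floor I took the mean chain rate per active initiator over Sunday's first 25.0 min, which gives 0.0264 min⁻¹ on eta's charge and a share of 68.7 %. I expected eta to beat this because its active initiator exceeds its monomer, whereas Sunday's monomer exceeded its active initiator.
- For the ceiling I charged Thursday's whole early gain to capture, which gives 0.105 min⁻¹ and a share of 89.7 %. This bound is rough, since it rests on a gap of 0.26 percentage points against a scatter of 0.3 points.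
- The forecast ranked eta > theta > gamma > epsilon, with eta at 80 % (range 60 % to 93 %), inside my bracket, and epsilon at 4.8 % (range 3.8 % to 6 %). Its ground for eta was that “initiator roughly matches monomer”.
- The flasks gave eta > theta > gamma > epsilon, with eta at 76.9 %, inside my bracket, and epsilon at 3.52 %, within tolerance but under the forecast's low end.

    free monomer + initiator → living end + monomer in chains (k = 0.724 M⁻¹ min⁻¹)
    free monomer + living end → monomer in chains + living end, rate k2*[living end]*[free monomer] (k = 0.167 M⁻¹ min⁻¹)
    living end + transfer agent → dead chain (kL = 0.0701 M⁻¹ min⁻¹)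
    initiator + impurity → spent initiator (k = 188 M⁻¹ min⁻¹)
    free monomer → uncatalysed product (k = 0.0111 min⁻¹)
    free monomer + monomer in chains → side product (k = 0.0353 M⁻¹ min⁻¹)

- In eta, the half-life of free monomer by capture alone, the other concentrations as charged, was 0.20 h, against 0.961 h by my loss constant, a ratio of 4.80. That race gives 82.8 %, and eta gave 76.9 % with 46 % of its initiator left at 2.50 h.
- In epsilon stopped at 40 min, the loss constant gives 61.9 % of the free monomer left; the computed flask held 60.7 %, with 2.53 % in chains.

Readings and results are simulated with constants of no real substance; scatter was added.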